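**Retrosynthetic overview**

1. Target 20 comes from the tri-O-benzyl flavone 19 by a single hydrogenolysis of the 7-, 2'- and 4'-O-benzyl groups.
2. 19 is cut into resorcinol 5 and the α-methoxy aroylacetate 16; one thermal annulation forms C4–C4a and O1–C2. Pyranone ring C is the only ring built and is closed last; rings A and B come intact from syringol and isovanillin.
3. The strategy rests on ring A (C4a, C5–OH, C6–OMe, C7–O, C8–OMe, C8a–O1), which is mirror-symmetric about the C4a···C7 axis. O1 and the 5-OH are therefore interchangeable and C4a is the only unsubstituted ring carbon, so the A-ring partner 5 has one CH and the annulation has only one possible regiochemical outcome.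
4. 5 is made from syringol (benzylation, double bromination, borylation, oxidation). 16 is made from isovanillin (benzylation, Dakin-type oxidation, benzylation, Vilsmeier formylation, ester aldol, oxidation) and ethyl methoxyacetate.

Key step: step 11

Remark on the chemistry: 15 and 16 are racemic (15 as a syn/anti mixture) and are used as such, because both centres are destroyed before the achiral target is reached.

**Route**

Step 1
Reactants: 1 2,6-dimethoxyphenol (syringol)
Product: 2 2-(benzyloxy)-1,3-dimethoxybenzene
Conditions: BnBr, K2CO3, DMF, 60 °C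
Reagents that add atoms: benzyl bromide, BrCc1ccccc1
Why: Williamson ether synthesis (SN2 of the phenoxide on benzyl bromide) should cap the oxygen that later becomes the 7-OH.

Step 2
Reactants: 2 2-(benzyloxy)-1,3-dimethoxybenzene
Product: 3 3-(benzyloxy)-1,5-dibromo-2,4-dimethoxybenzene
Conditions: NBS (2.1 equiv), MeCN, 0 °C to rt, dark
Reagents that add atoms: N-bromosuccinimide, O=C1CCC(=O)N1Br
Why: Electrophilic aromatic bromination should occur twice at the two equivalent carbons that are ortho to one methoxy group and para to the other, since the carbon para to the twisted central benzyloxy group is the least activated.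

Step 3
Reactants: 3 3-(benzyloxy)-1,5-dibromo-2,4-dimethoxybenzene
Product: 4 2,2'-[5-(benzyloxy)-4,6-dimethoxy-1,3-phenylene]bis(4,4,5,5-tetramethyl-1,3,2-dioxaborolane)
Conditions: B2pin2 (2.5 equiv), PdCl2(dppf) (5 mol%), KOAc, 1,4-dioxane, 90 °C
Reagents that add atoms: bis(pinacolato)diboron, CC1(C)OB(OC1(C)C)B1OC(C)(C)C(C)(C)O1
Why: Double Miyaura borylation (oxidative addition of each C–Br bond to zerovalent palladium, acetate-assisted transmetalation with the diboron, reductive elimination) is standard for electron-rich ortho-alkoxy aryl bromides.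

Step 4
Reactants: 4 2,2'-[5-(benzyloxy)-4,6-dimethoxy-1,3-phenylene]bis(4,4,5,5-tetramethyl-1,3,2-dioxaborolane)
Product: 5 5-(benzyloxy)-4,6-dimethoxybenzene-1,3-diol
Conditions: 30% H2O2, NaOH (aq), THF, 0 °C, argon; then Na2S2O3, dilute HCl to pH 5
Reagents that add atoms: hydrogen peroxide, OO
Why: Boronate oxidation (hydroperoxide adds to boron, the aryl group shifts from boron to oxygen) should place each hydroxyl exactly where bromine stood, and the cold, air-free conditions with a reductive quench protect the electron-rich resorcinol.

Step 5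
Reactants: 6 isovanillin (3-hydroxy-4-methoxybenzaldehyde)
Product: 7 3-(benzyloxy)-4-methoxybenzaldehyde
Conditions: BnBr, K2CO3, DMF, 60 °C
Reagents that add atoms: benzyl bromide, BrCc1ccccc1
Why: Williamson ether synthesis should protect the phenol that becomes the 4'-OH.

Step 6
Reactants: 7 3-(benzyloxy)-4-methoxybenzaldehyde
Product: 9 3-(benzyloxy)-4-methoxyphenol, via aryl formate 8 (not isolated)
Conditions: mCPBA, CH2Cl2, 0 °C to rt; aq NaHCO3 wash; then K2CO3 (cat.), MeOH, rt
Reagents that add atoms: 3-chloroperoxybenzoic acid (mCPBA), OOC(=O)c1cccc(Cl)c1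
Why: Baeyer–Villiger (Dakin-type) oxidation should work because the aryl group, activated by its para-methoxy substituent, migrates in the Criegee intermediate to give the formate, which base-catalysed methanolysis converts to the phenol.

Step 7
Reactants: 9 3-(benzyloxy)-4-methoxyphenol
Product: 10 2,4-bis(benzyloxy)-1-methoxybenzene
Conditions: BnBr, K2CO3, DMF, 60 °C
Reagents that add atoms: benzyl bromide, BrCc1ccccc1
Why: Williamson ether synthesis should protect the new phenol, the future 2'-OH.

Step 8
Reactants: 10 2,4-bis(benzyloxy)-1-methoxybenzene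
Product: 12 2,4-bis(benzyloxy)-5-methoxybenzaldehyde, via aryl iminium chloride 11 (not isolated)
Conditions: POCl3, DMF, 0 °C to 60 °C; then ice-water
Reagents that add atoms: N,N-dimethylformamide, CN(C)C=O; water, O
Why: Vilsmeier–Haack formylation should attack the one carbon that is ortho to one benzyloxy group and para to the other, because the carbon between the two benzyloxy groups is hindered and the remaining one is activated only by the methoxy group.

Step 9
Reactants: 12 2,4-bis(benzyloxy)-5-methoxybenzaldehyde; 13 ethyl methoxyacetate
Product: 15 ethyl 3-[2,4-bis(benzyloxy)-5-methoxyphenyl]-3-hydroxy-2-methoxypropanoate (racemic syn/anti mixture), via lithium enolate 14 (not isolated)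
Conditions: 13, LiN(iPr)2 (LDA), THF, −78 °C; then 12, −78 °C; AcOH quench at −78 °C
Reagents that add atoms: none
Why: Aldol addition of a preformed lithium ester enolate to a non-enolisable aldehyde should give the β-hydroxy ester; the two new stereocentres are left uncontrolled because one is oxidised in step 10 and the other becomes sp2 in step 11.

Step 10
Reactants: 15 ethyl 3-[2,4-bis(benzyloxy)-5-methoxyphenyl]-3-hydroxy-2-methoxypropanoate
Product: 16 ethyl 3-[2,4-bis(benzyloxy)-5-methoxyphenyl]-2-methoxy-3-oxopropanoate (racemic)
Conditions: Dess–Martin periodinane, CH2Cl2, 0 °C to rt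
Reagents that add atoms: none
Why: Dess–Martin oxidation of the benzylic secondary alcohol should give the β-keto ester under neutral, non-epimerising-irrelevant conditions that leave the benzyl ethers alone; the carbinol stereocentre is removed and the α-centre stays racemic and enolisable.

Step 11
Reactants: 5 5-(benzyloxy)-4,6-dimethoxybenzene-1,3-diol; 16 ethyl 3-[2,4-bis(benzyloxy)-5-methoxyphenyl]-2-methoxy-3-oxopropanoate
Product: 19 7-(benzyloxy)-2-[2,4-bis(benzyloxy)-5-methoxyphenyl]-5-hydroxy-3,6,8-trimethoxy-4H-chromen-4-one, via aroyl(methoxy)ketene 17 (not isolated), via 1,3-diketone 18 (not isolated)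
Conditions: 16 (1.2 equiv), Ph2O, 225 °C, argon sweep (EtOH and H2O distilled out)
Reagents that add atoms: none
Why: Heating should expel ethanol from 16 to give the α-oxoketene 17, which acylates 5 at its one ring CH (directly, or through the aryl ester followed by thermal acyl transfer) and so makes the C4–C4a bond of diketone 18; a flanking phenol oxygen then adds to the aryl ketone carbon and water leaves, which makes the O1–C2 bond. The closest known reaction is the Mentzer thermal pyrone synthesis, in which phloroglucinol-type phenols and aroylacetates, α-substituted ones included, give 5-hydroxyflavones without a catalyst. Ring C is the only ring closed, by 6-exo-trig attack of the phenol oxygen on the ketone carbonyl followed by dehydration to the aromatic 4-pyranone, whose C4 carbonyl is then chelated by the remaining 5-OH. No stereocentre is created, and the racemic α-carbon of 16 ends as the sp2 carbon C3 carrying its methoxy group. The step needs chemoselectivity (flavone over coumarin, productive C-acylation over dead-end O-acylation) rather than regiocontrol: the mirror plane of 5 makes the two hydroxyls and both closure modes identical, O-acylation is reversible at this temperature whereas cyclodehydration is not, and the neutral medium gives no help to Pechmann-type attack on the hindered, electron-rich aryl ketone. The 2'-O-benzyl group keeps 16 from closing on itself to a 4-hydroxycoumarin, and the 7-O-benzyl group keeps the central oxygen out of the acylation.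

Step 12
Reactants: 19 7-(benzyloxy)-2-[2,4-bis(benzyloxy)-5-methoxyphenyl]-5-hydroxy-3,6,8-trimethoxy-4H-chromen-4-one
Product: 20 5,7,2',4'-tetrahydroxy-3,6,8,5'-tetramethoxyflavone
Conditions: H2 (1 atm), palladium on carbon (Pd/C, 10 wt%), EtOAc/MeOH, rt
Reagents that add atoms: none
Why: Catalytic hydrogenolysis should cleave the three benzyl aryl ethers at atmospheric pressure while the methyl ethers and the conjugated, chelated pyranone are left untouched.

**Compound list**

1 | 2,6-dimethoxyphenol (syringol) | COc1cccc(OC)c1O | starting material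
2 | 2-(benzyloxy)-1,3-dimethoxybenzene | COc1cccc(OC)c1OCc1ccccc1 | intermediate
3 | 3-(benzyloxy)-1,5-dibromo-2,4-dimethoxybenzene | COc1c(Br)cc(Br)c(OC)c1OCc1ccccc1 | intermediate
4 | 2,2'-[5-(benzyloxy)-4,6-dimethoxy-1,3-phenylene]bis(4,4,5,5-tetramethyl-1,3,2-dioxaborolane) | COc1c(B2OC(C)(C)C(C)(C)O2)cc(B2OC(C)(C)C(C)(C)O2)c(OC)c1OCc1ccccc1 | intermediate
5 | 5-(benzyloxy)-4,6-dimethoxybenzene-1,3-diol | COc1c(O)cc(O)c(OC)c1OCc1ccccc1 | intermediate
6 | isovanillin (3-hydroxy-4-methoxybenzaldehyde) | COc1ccc(C=O)cc1O | starting material
7 | 3-(benzyloxy)-4-methoxybenzaldehyde | COc1ccc(C=O)cc1OCc1ccccc1 | intermediate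
8 | 3-(benzyloxy)-4-methoxyphenyl formate (not isolated) | COc1ccc(OC=O)cc1OCc1ccccc1 | intermediate
9 | 3-(benzyloxy)-4-methoxyphenol | COc1ccc(O)cc1OCc1ccccc1 | intermediate
10 | 2,4-bis(benzyloxy)-1-methoxybenzene | COc1ccc(OCc2ccccc2)cc1OCc1ccccc1 | intermediate
11 | N-{[2,4-bis(benzyloxy)-5-methoxyphenyl]methylidene}-N-methylmethanaminium chloride (not isolated) | COc1cc(C=[N+](C)C)c(OCc2ccccc2)cc1OCc1ccccc1.[Cl-] | intermediate
12 | 2,4-bis(benzyloxy)-5-methoxybenzaldehyde | COc1cc(C=O)c(OCc2ccccc2)cc1OCc1ccccc1 | intermediate
13 | ethyl methoxyacetate | CCOC(=O)COC | starting material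
14 | lithium enolate of ethyl methoxyacetate (not isolated) | CCOC([O-])=COC.[Li+] | intermediate
15 | ethyl 3-[2,4-bis(benzyloxy)-5-methoxyphenyl]-3-hydroxy-2-methoxypropanoate (racemic, syn/anti mixture) | CCOC(=O)C(OC)C(O)c1cc(OC)c(OCc2ccccc2)cc1OCc1ccccc1 | intermediate
16 | ethyl 3-[2,4-bis(benzyloxy)-5-methoxyphenyl]-2-methoxy-3-oxopropanoate (racemic) | CCOC(=O)C(OC)C(=O)c1cc(OC)c(OCc2ccccc2)cc1OCc1ccccc1 | intermediate
17 | 3-[2,4-bis(benzyloxy)-5-methoxyphenyl]-2-methoxy-3-oxoprop-1-en-1-one, the aroyl(methoxy)ketene (not isolated) | O=C=C(OC)C(=O)c1cc(OC)c(OCc2ccccc2)cc1OCc1ccccc1 | intermediate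
18 | 1-[4-(benzyloxy)-2,6-dihydroxy-3,5-dimethoxyphenyl]-3-[2,4-bis(benzyloxy)-5-methoxyphenyl]-2-methoxypropane-1,3-dione (racemic, not isolated) | COc1cc(C(=O)C(OC)C(=O)c2c(O)c(OC)c(OCc3ccccc3)c(OC)c2O)c(OCc2ccccc2)cc1OCc1ccccc1 | intermediate
19 | 7-(benzyloxy)-2-[2,4-bis(benzyloxy)-5-methoxyphenyl]-5-hydroxy-3,6,8-trimethoxy-4H-chromen-4-one | COc1cc(-c2oc3c(OC)c(OCc4ccccc4)c(OC)c(O)c3c(=O)c2OC)c(OCc2ccccc2)cc1OCc1ccccc1 | intermediate
20 | 5,7,2',4'-tetrahydroxy-3,6,8,5'-tetramethoxyflavone | COc1cc(-c2oc3c(OC)c(O)c(OC)c(O)c3c(=O)c2OC)c(O)cc1O | target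

**Step count**

Total: 12 steps. Longest linear sequence: 8 steps (isovanillin 6 to target 20, steps 5 to 12); the A-ring branch from syringol 1 is 6 steps to the target.

**Steps most likely to fail**

Step 11 (thermal annulation). At the temperature needed to generate the ketene, benzyl groups may migrate or be lost. The sequence may also stall at the reversible O-acyl stage, some material may close the other way to a coumarin, and C-acylation may be slow because the twisted alkoxy groups of 5 donate poorly to the reacting carbon. The fallback builds the same two bonds stepwise at low temperature; it sets out from 5 and from 12 and comes back to the route at 19, passing through 18 as an isolated compound. Hoesch acylation of 5 with methoxyacetonitrile (ZnCl2, HCl gas, Et2O, 0 °C) should precipitate 1-[4-(benzyloxy)-2,6-dihydroxy-3,5-dimethoxyphenyl]-2-methoxyethan-1-iminium chloride F1, and warm water should hydrolyse it to 1-[4-(benzyloxy)-2,6-dihydroxy-3,5-dimethoxyphenyl]-2-methoxyethan-1-one F2. Aldehyde 12 would be oxidised under Pinnick conditions (NaClO2, NaH2PO4, 2-methylbut-2-ene, tBuOH/H2O) to 2,4-bis(benzyloxy)-5-methoxybenzoic acid F3 and converted with (COCl)2 and catalytic DMF in CH2Cl2 into 2,4-bis(benzyloxy)-5-methoxybenzoyl chloride F4. Ketone F2, deprotonated three times with LiN(SiMe3)2 in THF at −78 °C, would be C-acylated by F4 (Baker–Venkataraman-type acylation of the ketone enolate) to give diketone 18. TsOH in toluene at 80 °C should then cyclodehydrate 18 to 19.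

Step 3 (double borylation). The second C–Br bond of the hindered, electron-rich ring may borylate incompletely, and protodebromination may compete. The fallback replaces the C–B detour by direct C–O coupling; it sets out from 3 and comes back at 5, so that step 4 is bypassed as well. Palladium-catalysed hydroxylation of both C–Br bonds with KOH (Pd2(dba)3 as zerovalent palladium source, tBuXPhos, 1,4-dioxane/H2O, 100 °C, argon), followed by acidification, should give 5 directly; no new compound is made.

Step 9 (ester aldol). The adduct may revert by retro-aldol cleavage on quench, the ester enolate may condense with itself, and addition to the hindered, electron-rich aldehyde may be slow. The fallback makes the same C–C bond at the ester oxidation level, so that no oxidation is needed; it sets out from 12 and comes back at 16, bypassing 15 and step 10. Oxidative esterification of 12 (I2, KOH, EtOH, 0 °C) should give ethyl 2,4-bis(benzyloxy)-5-methoxybenzoate F5. Crossed Claisen condensation of F5 with lithium enolate 14 (2.2 equiv, from 13 and LiN(iPr)2, THF, −78 °C to 0 °C, acidic quench) should give 16.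

**Further compounds**

F1 | step 11 | 1-[4-(benzyloxy)-2,6-dihydroxy-3,5-dimethoxyphenyl]-2-methoxyethan-1-iminium chloride | COCC(=[NH2+])c1c(O)c(OC)c(OCc2ccccc2)c(OC)c1O.[Cl-]
F2 | step 11 | 1-[4-(benzyloxy)-2,6-dihydroxy-3,5-dimethoxyphenyl]-2-methoxyethan-1-one | COCC(=O)c1c(O)c(OC)c(OCc2ccccc2)c(OC)c1O
F3 | step 11 | 2,4-bis(benzyloxy)-5-methoxybenzoic acid | COc1cc(C(=O)O)c(OCc2ccccc2)cc1OCc1ccccc1
F4 | step 11 | 2,4-bis(benzyloxy)-5-methoxybenzoyl chloride | COc1cc(C(=O)Cl)c(OCc2ccccc2)cc1OCc1ccccc1
F0 | step 3 | none | none
F5 | step 9 | ethyl 2,4-bis(benzyloxy)-5-methoxybenzoate | CCOC(=O)c1cc(OC)c(OCc2ccccc2)cc1OCc1ccccc1
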